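**Plan**
- Retrosynthesis: the two N–Si bonds and the quinone oxidation level go first. The six-membered ring is then cut between the carbonyl carbon flanked by the prenyl-bearing and an indolyl-bearing carbon and that indolyl-bearing carbon (the one next to C–OMe). Next come the bond from the other oxygenated carbon to the C(OMe)=C(indolyl) unit, and the indolyl and prenyl bonds to a squarate ring.
- Enabling feature: the para-dioxygenated ring contains a C(=O)–C(prenyl)=C(indolyl)–C(–O) half that is a cyclobutenone in disguise, and a C(OMe)=C(indolyl) edge that is an α-methoxyalkenyl group. The ring is therefore the 6π-electrocyclization product of a dienylketene released by 4π opening of a temporary four-membered ring.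
- Forward: dimethyl squarate takes up the first indole (as its C3-lithio derivative) and an allyl group (made prenyl by cross-metathesis), with one carbonyl transposition. The second indole enters as an α-methoxyalkenyllithium (ynol ether, syn-hydrostannation, tin–lithium exchange); its addition and a second transposition give the 4-alkenyl-4-hydroxycyclobutenone.
- Thermolysis opens the four-membered ring and closes the six-membered ring as the hydroquinone; Ag2O oxidation and fluoride desilylation finish the synthesis.
- Stereochemistry: the target has no stereocentre and no stereogenic alkene. The carbinol centres of the cyclobutenones are racemic and vanish on aromatization. The (E)-stannane geometry only serves to put hydrogen, not indole, inside at the cyclization terminus.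

Key step: step 7

Assumption: compounds 1, 2 and 9 are taken as commercial; all cyclobutenone intermediates are racemic, and their stereocentre is erased in step 7.

**Step 1**
Reactants: 1 3-bromo-1-(triisopropylsilyl)-1H-indole; 2 dimethyl squarate
Product: 5 2,3-dimethoxy-4-[1-(triisopropylsilyl)-1H-indol-3-yl]-4-(trimethylsilyloxy)cyclobut-2-en-1-one (racemic), via 3-lithio-1-(triisopropylsilyl)indole 3 (not isolated), via lithium alkoxide adduct 4 (not isolated)
Conditions: t-BuLi (2 equiv), THF, -78 °C; add to 2, THF, -78 °C; TMSCl, -78 to 0 °C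
Reagents that add atoms: chlorotrimethylsilane, C[Si](C)(C)Cl
Why: Bromine–lithium exchange gives the C3-lithioindole (the bulky N-silyl group blocks migration to C2), which should add 1,2 to one squarate carbonyl, and the tertiary alkoxide is capped as its silyl ether, all standard squarate ester chemistry.

**Step 2**
Reactants: 5 2,3-dimethoxy-4-[1-(triisopropylsilyl)-1H-indol-3-yl]-4-(trimethylsilyloxy)cyclobut-2-en-1-one
Product: 7 3-allyl-2-methoxy-4-[1-(triisopropylsilyl)-1H-indol-3-yl]-4-(trimethylsilyloxy)cyclobut-2-en-1-one (racemic), via bromomagnesium alkoxide 6 (not isolated)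
Conditions: allylMgBr, THF, -78 °C; TFAA (1.05 equiv), -78 °C; aq. NaHCO3
Reagents that add atoms: allylmagnesium bromide, C=CC[Mg]Br; water, O (carbonyl oxygen, delivered on work-up)
Why: The Grignard reagent adds to the only carbonyl and trifluoroacetylation of the new alkoxide (the silyl ether is not activated) triggers ionization to a methoxy-stabilized cyclobutenyl cation that is hydrolysed at the distal methoxy carbon, the 1,3-carbonyl transposition known from the conversion of squarate adducts into alkoxycyclobutenediones; conjugate addition–elimination would give the same enone.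

**Step 3**
Reactants: 7 3-allyl-2-methoxy-4-[1-(triisopropylsilyl)-1H-indol-3-yl]-4-(trimethylsilyloxy)cyclobut-2-en-1-one
Product: 8 2-methoxy-3-(3-methylbut-2-en-1-yl)-4-[1-(triisopropylsilyl)-1H-indol-3-yl]-4-(trimethylsilyloxy)cyclobut-2-en-1-one (racemic)
Conditions: 2-methyl-2-butene (excess), second-generation Grubbs catalyst (H2IMes)(PCy3)Cl2Ru=CHPh (5 mol %), CH2Cl2, 40 °C
Reagents that add atoms: 2-methyl-2-butene, CC=C(C)C
Why: Olefin cross-metathesis of a terminal allyl group with 2-methyl-2-butene is the standard way to a prenyl group, and the tetrasubstituted ring alkene is inert to the catalyst.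

**Step 4**
Reactants: 9 chloroacetaldehyde dimethyl acetal; 1 3-bromo-1-(triisopropylsilyl)-1H-indole
Product: 12 3-(methoxyethynyl)-1-(triisopropylsilyl)-1H-indole, via lithium methoxyacetylide 10 (not isolated), via (methoxyethynyl)zinc chloride 11 (not isolated)
Conditions: LiNEt2 (3 equiv), THF, 0 °C; ZnCl2, 0 °C; 1, Pd(P(t-Bu)3)2 (3 mol %), THF, rt to 40 °C
Reagents that add atoms: none
Why: Twofold elimination (methanol, then HCl) and deprotonation of the chloroacetal gives the alkoxyacetylide, which after transmetalation to zinc should undergo Negishi alkynylation of the heteroaryl bromide.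

**Step 5**
Reactants: 12 3-(methoxyethynyl)-1-(triisopropylsilyl)-1H-indole
Product: 13 (E)-tributyl{1-methoxy-2-[1-(triisopropylsilyl)-1H-indol-3-yl]ethenyl}stannane
Conditions: Bu3SnH, Pd(PPh3)4 (2 mol %), THF, 0 °C
Reagents that add atoms: tributyltin hydride, CCCC[SnH](CCCC)CCCC
Why: Palladium-catalysed hydrostannation of 1-alkoxyalkynes is a syn addition that places tin on the oxygen-bearing carbon, so hydrogen and tin end up cis and the alkene geometry is set as (E).

**Step 6**
Reactants: 13 (E)-tributyl{1-methoxy-2-[1-(triisopropylsilyl)-1H-indol-3-yl]ethenyl}stannane; 8 2-methoxy-3-(3-methylbut-2-en-1-yl)-4-[1-(triisopropylsilyl)-1H-indol-3-yl]-4-(trimethylsilyloxy)cyclobut-2-en-1-one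
Product: 16 4-hydroxy-4-{(Z)-1-methoxy-2-[1-(triisopropylsilyl)-1H-indol-3-yl]ethenyl}-2-(3-methylbut-2-en-1-yl)-3-[1-(triisopropylsilyl)-1H-indol-3-yl]cyclobut-2-en-1-one (racemic), via alkenyllithium 14 (not isolated), via lithium alkoxide adduct 15 (not isolated)
Conditions: n-BuLi, THF, -78 °C; 8, -78 °C; aq. NH4Cl; pyridinium p-toluenesulfonate (cat.), THF–H2O, 0 °C
Reagents that add atoms: water, O (carbonyl oxygen)
Why: Tin–lithium exchange with retention gives a configurationally stable α-alkoxyalkenyllithium that adds to the only carbonyl of 8, and mild acid then ionizes the silyloxy carbinol at the indol-3-yl carbon and water enters at the methoxy carbon (a 1,3-carbonyl transposition of the Stork–Danheiser type), so the carbinol lands beside the indolyl carbon and the carbonyl beside the prenyl carbon by construction; the new carbinol centre is racemic.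

**Step 7**
Reactants: 16 4-hydroxy-4-{(Z)-1-methoxy-2-[1-(triisopropylsilyl)-1H-indol-3-yl]ethenyl}-2-(3-methylbut-2-en-1-yl)-3-[1-(triisopropylsilyl)-1H-indol-3-yl]cyclobut-2-en-1-one
Product: 19 2-methoxy-5-(3-methylbut-2-en-1-yl)-3,6-bis[1-(triisopropylsilyl)-1H-indol-3-yl]benzene-1,4-diol, via dienylketene 17 (not isolated), via cyclohexadienone 18 (not isolated)
Conditions: toluene (degassed), 110 °C, argon
Reagents that add atoms: none
Why: Heating should trigger conrotatory 4π electrocyclic opening of the cyclobutenone (cleavage of the bond between the carbonyl carbon and the carbinol carbon) to dienylketene 17, with the hydroxyl rotated outward and the methoxyalkenyl group inward, cis to the ketene. The ketene carbon, flanked by the prenyl-bearing carbon, then bonds to the indolyl-bearing alkene terminus in a 6π electrocyclization that closes the six-membered ring as cyclohexadienone 18, which tautomerizes to the aromatic hydroquinone 19. The closest known reaction is the thermal ring expansion of 4-alkenyl-4-hydroxycyclobutenones to hydroquinones (Moore–Liebeskind type), which also tolerates α-alkoxyalkenyl groups such as lithiated cyclic enol ethers. The only new sp3 centre, the CH(indolyl) carbon of 18, forms racemic and is destroyed by enolization, so no stereocontrol is needed. The selectivity required is torquoselectivity in the ring opening, secured by the strong outward preference of the donor hydroxyl, which also keeps the hydroxyl from lactonizing onto the ketene; the (Z)-alkene geometry places hydrogen rather than indole inside at the terminus. Closure onto the ring-bound indole is not competitive because it would form a five-membered ring outside the electrocyclic manifold.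

**Step 8**
Reactants: 19 2-methoxy-5-(3-methylbut-2-en-1-yl)-3,6-bis[1-(triisopropylsilyl)-1H-indol-3-yl]benzene-1,4-diol
Product: 20 2-methoxy-5-(3-methylbut-2-en-1-yl)-3,6-bis[1-(triisopropylsilyl)-1H-indol-3-yl]cyclohexa-2,5-diene-1,4-dione
Conditions: Ag2O, MgSO4, CH2Cl2, rt
Reagents that add atoms: none
Why: Ag2O is the standard mild oxidant for hydroquinone-to-quinone conversion after such ring expansions and should leave the N-silylindoles and the prenyl alkene untouched.

**Step 9**
Reactants: 20 2-methoxy-5-(3-methylbut-2-en-1-yl)-3,6-bis[1-(triisopropylsilyl)-1H-indol-3-yl]cyclohexa-2,5-diene-1,4-dione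
Product: 21 3,6-di(1H-indol-3-yl)-2-methoxy-5-(3-methylbut-2-en-1-yl)cyclohexa-2,5-diene-1,4-dione (CNP0506434.0)
Conditions: TBAF (2.2 equiv), AcOH (2.2 equiv), THF, 0 °C
Reagents that add atoms: none
Why: Fluoride cleaves the two N–Si bonds, which are labile because each indole is a vinylogous amide of the quinone, and the acetic acid buffer should prevent displacement of the vinylogous-ester methoxy group.

**Compound list**
1 | 3-bromo-1-(triisopropylsilyl)-1H-indole | Brc1cn([Si](C(C)C)(C(C)C)C(C)C)c2ccccc12 | starting material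
2 | dimethyl squarate (3,4-dimethoxycyclobut-3-ene-1,2-dione) | COC1=C(OC)C(=O)C1=O | starting material
3 | 3-lithio-1-(triisopropylsilyl)-1H-indole | [Li]c1cn([Si](C(C)C)(C(C)C)C(C)C)c2ccccc12 | intermediate
4 | lithium 2,3-dimethoxy-4-oxo-1-[1-(triisopropylsilyl)-1H-indol-3-yl]cyclobut-2-en-1-olate (racemic) | COC1=C(OC)C(O[Li])(c2cn([Si](C(C)C)(C(C)C)C(C)C)c3ccccc23)C1=O | intermediate
5 | 2,3-dimethoxy-4-[1-(triisopropylsilyl)-1H-indol-3-yl]-4-(trimethylsilyloxy)cyclobut-2-en-1-one (racemic) | COC1=C(OC)C(O[Si](C)(C)C)(c2cn([Si](C(C)C)(C(C)C)C(C)C)c3ccccc23)C1=O | intermediate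
6 | bromomagnesium 1-allyl-2,3-dimethoxy-4-[1-(triisopropylsilyl)-1H-indol-3-yl]-4-(trimethylsilyloxy)cyclobut-2-en-1-olate (diastereomer mixture) | C=CCC1(O[Mg]Br)C(OC)=C(OC)C1(O[Si](C)(C)C)c1cn([Si](C(C)C)(C(C)C)C(C)C)c2ccccc12 | intermediate
7 | 3-allyl-2-methoxy-4-[1-(triisopropylsilyl)-1H-indol-3-yl]-4-(trimethylsilyloxy)cyclobut-2-en-1-one (racemic) | C=CCC1=C(OC)C(=O)C1(O[Si](C)(C)C)c1cn([Si](C(C)C)(C(C)C)C(C)C)c2ccccc12 | intermediate
8 | 2-methoxy-3-(3-methylbut-2-en-1-yl)-4-[1-(triisopropylsilyl)-1H-indol-3-yl]-4-(trimethylsilyloxy)cyclobut-2-en-1-one (racemic) | CC(C)=CCC1=C(OC)C(=O)C1(O[Si](C)(C)C)c1cn([Si](C(C)C)(C(C)C)C(C)C)c2ccccc12 | intermediate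
9 | chloroacetaldehyde dimethyl acetal (2-chloro-1,1-dimethoxyethane) | COC(CCl)OC | starting material
10 | lithium methoxyacetylide | [Li]C#COC | intermediate
11 | (methoxyethynyl)zinc chloride | Cl[Zn]C#COC | intermediate
12 | 3-(methoxyethynyl)-1-(triisopropylsilyl)-1H-indole | COC#Cc1cn([Si](C(C)C)(C(C)C)C(C)C)c2ccccc12 | intermediate
13 | (E)-tributyl{1-methoxy-2-[1-(triisopropylsilyl)-1H-indol-3-yl]ethenyl}stannane | CO/C(=C\c1cn([Si](C(C)C)(C(C)C)C(C)C)c2ccccc12)[Sn](CCCC)(CCCC)CCCC | intermediate
14 | (Z)-{1-methoxy-2-[1-(triisopropylsilyl)-1H-indol-3-yl]ethenyl}lithium | CO/C([Li])=C\c1cn([Si](C(C)C)(C(C)C)C(C)C)c2ccccc12 | intermediate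
15 | lithium 2-methoxy-1-{(Z)-1-methoxy-2-[1-(triisopropylsilyl)-1H-indol-3-yl]ethenyl}-3-(3-methylbut-2-en-1-yl)-4-[1-(triisopropylsilyl)-1H-indol-3-yl]-4-(trimethylsilyloxy)cyclobut-2-en-1-olate (diastereomer mixture) | CO/C(=C\c1cn([Si](C(C)C)(C(C)C)C(C)C)c2ccccc12)C1(O[Li])C(OC)=C(CC=C(C)C)C1(O[Si](C)(C)C)c1cn([Si](C(C)C)(C(C)C)C(C)C)c2ccccc12 | intermediate
16 | 4-hydroxy-4-{(Z)-1-methoxy-2-[1-(triisopropylsilyl)-1H-indol-3-yl]ethenyl}-2-(3-methylbut-2-en-1-yl)-3-[1-(triisopropylsilyl)-1H-indol-3-yl]cyclobut-2-en-1-one (racemic) | CO/C(=C\c1cn([Si](C(C)C)(C(C)C)C(C)C)c2ccccc12)C1(O)C(=O)C(CC=C(C)C)=C1c1cn([Si](C(C)C)(C(C)C)C(C)C)c2ccccc12 | intermediate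
17 | dienylketene: 4-hydroxy-5-methoxy-2-(3-methylbut-2-en-1-yl)-3,6-bis[1-(triisopropylsilyl)-1H-indol-3-yl]hexa-1,3,5-trien-1-one (hydroxyl trans to the ketene-bearing carbon) | O=C=C(CC=C(C)C)/C(c1cn([Si](C(C)C)(C(C)C)C(C)C)c2ccccc12)=C(/O)\C(OC)=C\c1cn([Si](C(C)C)(C(C)C)C(C)C)c2ccccc12 | intermediate
18 | 4-hydroxy-5-methoxy-2-(3-methylbut-2-en-1-yl)-3,6-bis[1-(triisopropylsilyl)-1H-indol-3-yl]cyclohexa-2,4-dien-1-one (racemic) | O=C1C(CC=C(C)C)=C(c2cn([Si](C(C)C)(C(C)C)C(C)C)c3ccccc23)C(O)=C(OC)C1c1cn([Si](C(C)C)(C(C)C)C(C)C)c2ccccc12 | intermediate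
19 | 2-methoxy-5-(3-methylbut-2-en-1-yl)-3,6-bis[1-(triisopropylsilyl)-1H-indol-3-yl]benzene-1,4-diol | COc1c(O)c(-c2cn([Si](C(C)C)(C(C)C)C(C)C)c3ccccc23)c(CC=C(C)C)c(O)c1-c1cn([Si](C(C)C)(C(C)C)C(C)C)c2ccccc12 | intermediate
20 | 2-methoxy-5-(3-methylbut-2-en-1-yl)-3,6-bis[1-(triisopropylsilyl)-1H-indol-3-yl]cyclohexa-2,5-diene-1,4-dione | COC1=C(c2cn([Si](C(C)C)(C(C)C)C(C)C)c3ccccc23)C(=O)C(CC=C(C)C)=C(c2cn([Si](C(C)C)(C(C)C)C(C)C)c3ccccc23)C1=O | intermediate
21 | 3,6-di(1H-indol-3-yl)-2-methoxy-5-(3-methylbut-2-en-1-yl)cyclohexa-2,5-diene-1,4-dione | COC1=C(c2c[nH]c3ccccc23)C(=O)C(CC=C(C)C)=C(c2c[nH]c3ccccc23)C1=O | target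

**Step count and risks**
Total step count: 9. Longest linear sequence: 7 steps (1, 2, 3, 6, 7, 8, 9); steps 4 and 5 form the second branch.

Steps most likely to fail:

- Step 6. Proton transfer from the doubly allylic CH2 of 8 to the alkenyllithium may compete with carbonyl addition, and the new enol ether may hydrolyse during the acid-promoted transposition. Fallback: setting out from 8, 1 M HCl in THF at 0 °C completes the hydrolysis to 3-(3-methylbut-2-en-1-yl)-4-[1-(triisopropylsilyl)-1H-indol-3-yl]cyclobut-3-ene-1,2-dione F1 before any enol ether exists. Alkenyllithium 14 is then added to F1 at -78 °C. The carbonyl next to the prenyl carbon is deactivated as a doubly vinylogous amide of the indole nitrogen, so attack should fall on the carbonyl next to the indolyl carbon and give the lithium alkoxide F2. A neutral ammonium chloride quench converts F2 into 16, where the route is rejoined. Regiochemistry then rests on electronic bias instead of construction, but no acid is used after the enol ether is in place.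

- Step 7. The ketene may be captured by the free hydroxyl (lactonization) if the ring opening rotates the wrong way, the tertiary carbinol may ionize at high temperature, and the 6π closure may be slow at the crowded terminus. Fallback: from 16, TMSCl and imidazole in DMF should give the trimethylsilyl ether F3. Its ring expansion (p-xylene, 138 °C) uses the silyloxy group as the outward-rotating donor and leaves no free hydroxyl to add to the ketene or to ionize; it should give the mono-silyl ether F4 of the hydroquinone. Methanol with a trace of citric acid removes the silyl group and returns 19.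

- Step 5. Tin may be delivered in part to the aryl-bearing carbon, and the α-alkoxyalkenylstannane may protodestannylate on purification. Fallback: from 12, syn addition of HI (generated from TMSI and one equivalent of water, CH2Cl2, -78 °C), whose regiochemistry is fixed by protonation at the carbon remote from oxygen, should give (E)-3-(2-iodo-2-methoxyethenyl)-1-(triisopropylsilyl)-1H-indole F5. Iodine–lithium exchange with t-BuLi (THF, -78 °C) then delivers 14 directly, and the route is rejoined in step 6 without tin.

**Further compounds**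
F1 | step 6 | 3-(3-methylbut-2-en-1-yl)-4-[1-(triisopropylsilyl)-1H-indol-3-yl]cyclobut-3-ene-1,2-dione | CC(C)=CCC1=C(c2cn([Si](C(C)C)(C(C)C)C(C)C)c3ccccc23)C(=O)C1=O
F2 | step 6 | lithium alkoxide of 16 | CO/C(=C\c1cn([Si](C(C)C)(C(C)C)C(C)C)c2ccccc12)C1(O[Li])C(=O)C(CC=C(C)C)=C1c1cn([Si](C(C)C)(C(C)C)C(C)C)c2ccccc12
F3 | step 7 | trimethylsilyl ether of 16 | CO/C(=C\c1cn([Si](C(C)C)(C(C)C)C(C)C)c2ccccc12)C1(O[Si](C)(C)C)C(=O)C(CC=C(C)C)=C1c1cn([Si](C(C)C)(C(C)C)C(C)C)c2ccccc12
F4 | step 7 | 3-methoxy-6-(3-methylbut-2-en-1-yl)-2,5-bis[1-(triisopropylsilyl)-1H-indol-3-yl]-4-(trimethylsilyloxy)phenol | COc1c(O[Si](C)(C)C)c(-c2cn([Si](C(C)C)(C(C)C)C(C)C)c3ccccc23)c(CC=C(C)C)c(O)c1-c1cn([Si](C(C)C)(C(C)C)C(C)C)c2ccccc12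
F5 | step 5 | (E)-3-(2-iodo-2-methoxyethenyl)-1-(triisopropylsilyl)-1H-indole | CO/C(I)=C\c1cn([Si](C(C)C)(C(C)C)C(C)C)c2ccccc12
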